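**Retrosynthetic overview**

1. Target 19 ⇒ desilylation of 18 ⇒ tertiary ester bond between ketol 14 and aroyl chloride 17 (the only free OH at that stage is the C7 hydroxyl).
2. Ring B (formed second) ⇒ C7–C8 bond by a carbene-catalysed intramolecular aldehyde-to-ketone acyl-anion addition (crossed benzoin) of keto aldehyde 13; this closes the carbocycle onto the intact pyran and creates the quaternary carbinol C7.
3. 13 ⇒ C5–C6 bond and the C6 stereocentre by a copper-catalysed vinylogous Mukaiyama aldol of the ring-locked silyl dienol ether 11 (from pyran aldehyde 10) with methylglyoxal.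
4. Ring A (formed first) ⇒ 10 from diol 8 by mono-oxidation and amine-triggered 6-endo closure; the two identical CH2OH groups on one alkene carbon mean no alkene geometry has to be controlled.
5. 8 ⇒ alkylidene malonate 7 ⇒ enol triflate of diethyl acetylmalonate plus a pentenynyl unit from crotonaldehyde.

Assumption: 4-hydroxy-2-methoxy-6-methylbenzoic acid (15) is bought as a catalogue compound; atom labels C1–C8a and O2 used below are those of the 1H-isochromene core of the target.

**Step 1**
Reactants: 1 (E)-but-2-enal (crotonaldehyde)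
Product: 2 (3E)-1,1-dibromopenta-1,3-diene
Conditions: CBr4 (2 equiv), PPh3 (2 equiv), Zn (2 equiv), CH2Cl2, 23 °C; then 1, 0 → 23 °C
Reagents that add atoms: carbon tetrabromide, BrC(Br)(Br)Br
Why: Corey–Fuchs dibromo-olefination (Wittig reaction of Ph3P=CBr2) turns the cheap enal into a masked (E)-pent-3-en-1-yne without touching the E alkene.

**Step 2**
Reactants: 3 diethyl 2-acetylpropanedioate (diethyl acetylmalonate)
Product: 4 diethyl 2-{1-[(trifluoromethanesulfonyl)oxy]ethylidene}propanedioate
Conditions: Tf2O (1.1 equiv), Et3N (1.2 equiv), CH2Cl2, −78 → 0 °C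
Reagents that add atoms: trifluoromethanesulfonic anhydride, O=S(=O)(OS(=O)(=O)C(F)(F)F)C(F)(F)F
Why: Enol triflate formation on the fully enolised tricarbonyl compound; the alkene carbon carries two identical ester groups, so there is no geometry to control.

**Step 3**
Reactants: 2 (3E)-1,1-dibromopenta-1,3-diene; 4 diethyl 2-{1-[(trifluoromethanesulfonyl)oxy]ethylidene}propanedioate
Product: 7 diethyl 2-[(5E)-hept-5-en-3-yn-2-ylidene]propanedioate, via lithium pentenynide 5 (not isolated), via pentenynylzinc chloride 6 (not isolated)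
Conditions: 2, n-BuLi (2.05 equiv), THF, −78 → 0 °C; ZnCl2 (1.1 equiv), 0 °C; then 4, Pd(PPh3)4 (3 mol %), 23 °C
Reagents that add atoms: none
Why: Second stage of the Corey–Fuchs sequence (Fritsch–Buttenberg–Wiechell rearrangement to the acetylide), Li-to-Zn exchange and Negishi alkynylation of the electron-poor enol triflate, which adds oxidatively with ease.

**Step 4**
Reactants: 7 diethyl 2-[(5E)-hept-5-en-3-yn-2-ylidene]propanedioate
Product: 8 2-[(5E)-hept-5-en-3-yn-2-ylidene]propane-1,3-diol
Conditions: i-Bu2AlH (4.5 equiv), CH2Cl2, −78 → 0 °C; aqueous potassium sodium tartrate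
Reagents that add atoms: none
Why: 1,2-Reduction of both conjugated esters by the Lewis-acidic aluminium hydride (the usual outcome for alkylidene malonates) leaves the enyne intact and gives two constitutionally identical allylic CH2OH groups.

**Step 5**
Reactants: 8 2-[(5E)-hept-5-en-3-yn-2-ylidene]propane-1,3-diol
Product: 10 4-methyl-6-[(1E)-prop-1-en-1-yl]-2H-pyran-3-carbaldehyde, via hydroxy enynal 9 (not isolated)
Conditions: TEMPO (10 mol %), PhI(OAc)2 (1.05 equiv), CH2Cl2, 0 °C; then pyrrolidine (1.2 equiv), AcOH (1.2 equiv), 23 °C; aqueous NaHCO3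
Reagents that add atoms: none
Why: Proposed new method: oxoammonium mono-oxidation of one allylic CH2OH (the second is deactivated once the enal exists) gives 9 as a mixture of alkene isomers; pyrrolidine then adds 1,6 to the ynenal (through its iminium ion) to give a vinamidinium-type push–pull diene whose C=C bonds rotate freely, so both isomers converge by attack of the CH2OH oxygen on C3 and loss of pyrrolidine (addition–elimination) to the 6-endo product, which avoids the 5-exo (furan) mode that π-acids impose on (Z)-enynols; the closest known reactions are 1,6-additions of secondary amines to enynones and amine-mediated 2H-pyran syntheses.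

**Step 6**
Reactants: 10 4-methyl-6-[(1E)-prop-1-en-1-yl]-2H-pyran-3-carbaldehyde
Product: 11 tert-butyl(dimethyl)[({4-methylidene-6-[(1E)-prop-1-en-1-yl]-2H-pyran-3(4H)-ylidene}methyl)oxy]silane
Conditions: TBSOTf (1.2 equiv), Et3N (2 equiv), Et2O, −78 → 0 °C; used at once
Reagents that add atoms: tert-butyldimethylsilyl trifluoromethanesulfonate, CC(C)(C)[Si](C)(C)OS(=O)(=O)C(F)(F)F
Why: Soft enolisation (O-silylation of the formyl group, then loss of a proton from the adjacent 4-methyl group) gives a silyl dienol ether that ring A locks s-cis, so the alkene regenerated in the next step must have the formyl group cis to the new side chain.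

**Step 7**
Reactants: 11 tert-butyl(dimethyl)[({4-methylidene-6-[(1E)-prop-1-en-1-yl]-2H-pyran-3(4H)-ylidene}methyl)oxy]silane; 12 2-oxopropanal (methylglyoxal, commercial 40 % aqueous solution, distilled from P2O5 before use)
Product: 13 4-[(2R)-2-{[tert-butyl(dimethyl)silyl]oxy}-3-oxobutyl]-6-[(1E)-prop-1-en-1-yl]-2H-pyran-3-carbaldehyde
Conditions: 12 (1.5 equiv), [Cu((R,R)-t-Bu-box)](SbF6)2 (10 mol %; box = 2,2′-(propane-2,2-diyl)bis(4-tert-butyl-4,5-dihydrooxazole)), CH2Cl2, −78 → −40 °C
Reagents that add atoms: none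
Why: Catalytic enantioselective vinylogous Mukaiyama aldol reaction: the copper–bis(oxazoline) complex binds methylglyoxal through both carbonyl oxygens, the diene attacks the aldehyde carbon through its exocyclic CH2 terminus (the α-position is fully substituted), and the silyl group passes to the new alkoxide. The (R,R)-ligand is expected to give the 6R carbinol by analogy with glyoxylate additions, where (S,S) gives S. Any [4+2] silyl acetal that forms should open under the Lewis acid to the more stable push–pull aldehyde.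

**Step 8 (key step)**
Reactants: 13 4-[(2R)-2-{[tert-butyl(dimethyl)silyl]oxy}-3-oxobutyl]-6-[(1E)-prop-1-en-1-yl]-2H-pyran-3-carbaldehyde
Product: 14 (6R,7S)-6-{[tert-butyl(dimethyl)silyl]oxy}-7-hydroxy-7-methyl-3-[(1E)-prop-1-en-1-yl]-6,7-dihydro-1H-isochromen-8(5H)-one
Conditions: (5aS,10bR)-2-(pentafluorophenyl)-5a,10b-dihydro-4H,6H-indeno[2,1-b][1,2,4]triazolo[4,3-d][1,4]oxazin-2-ium tetrafluoroborate (10 mol %), i-Pr2NEt (20 mol %), toluene, 23 °C
Reagents that add atoms: none
Why: Proposed new method: an NHC-catalysed intramolecular crossed aldehyde–ketone benzoin reaction in which the Breslow intermediate at the ring A formyl carbon (C8, an acyl anion equivalent) adds 6-exo to the methyl ketone carbon C7, joining two carbonyl carbons and closing ring B. The closest known reaction is the triazolium-catalysed cyclisation of 2-(3-oxobutyl)benzaldehydes to 2-hydroxy-2-methyl-1-tetralones; the pyran aldehyde is a less electrophilic, vinylogous formyl group, but it has the same geometry and cannot enolise. C7 is set by the catalyst's choice of ketone face, so the hydroxyl ends trans to the C6 silyloxy group (7S). The catalyst enantiomer to use is the one that gives the S ketol in the tetralone benchmark; the descriptor written is my best assignment and should be confirmed on that benchmark. The weak base leaves the C6 centre, which is α to the ketone, unepimerised.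

**Step 9**
Reactants: 15 4-hydroxy-2-methoxy-6-methylbenzoic acid
Product: 17 4-{[tert-butyl(dimethyl)silyl]oxy}-2-methoxy-6-methylbenzoyl chloride, via bis-silyl ester 16 (not isolated)
Conditions: TBSCl (2.1 equiv), Et3N (2.1 equiv), DMAP (5 mol %), CH2Cl2, 23 °C; then (COCl)2 (1.2 equiv), DMF (cat.), 0 → 23 °C
Reagents that add atoms: tert-butyldimethylsilyl chloride, CC(C)(C)[Si](C)(C)Cl; oxalyl chloride, O=C(Cl)C(=O)Cl
Why: Silylation of both acidic OH groups, then exchange of the silyl ester with oxalyl chloride/DMF under neutral conditions, gives the acid chloride while the aryl silyl ether stays on.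

**Step 10**
Reactants: 14 (6R,7S)-6-{[tert-butyl(dimethyl)silyl]oxy}-7-hydroxy-7-methyl-3-[(1E)-prop-1-en-1-yl]-6,7-dihydro-1H-isochromen-8(5H)-one; 17 4-{[tert-butyl(dimethyl)silyl]oxy}-2-methoxy-6-methylbenzoyl chloride
Product: 18 (6R,7S)-6-{[tert-butyl(dimethyl)silyl]oxy}-7-methyl-8-oxo-3-[(1E)-prop-1-en-1-yl]-5,6,7,8-tetrahydro-1H-isochromen-7-yl 4-{[tert-butyl(dimethyl)silyl]oxy}-2-methoxy-6-methylbenzoate
Conditions: LiN(SiMe3)2 (1.05 equiv), THF, −78 °C; then 17 (1.3 equiv), −78 → 0 °C
Reagents that add atoms: none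
Why: Acylation of the lithium alkoxide of the tertiary α-ketol with the hindered aroyl chloride (the alkoxide/acid chloride method used for tert-alkyl esters of 2,6-disubstituted benzoic acids); only the C7 hydroxyl is free and no stereocentre is touched.

**Step 11**
Reactants: 18 (6R,7S)-6-{[tert-butyl(dimethyl)silyl]oxy}-7-methyl-8-oxo-3-[(1E)-prop-1-en-1-yl]-5,6,7,8-tetrahydro-1H-isochromen-7-yl 4-{[tert-butyl(dimethyl)silyl]oxy}-2-methoxy-6-methylbenzoate
Product: 19 (6R,7S)-6-hydroxy-7-methyl-8-oxo-3-[(1E)-prop-1-en-1-yl]-5,6,7,8-tetrahydro-1H-isochromen-7-yl 4-hydroxy-2-methoxy-6-methylbenzoate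
Conditions: Bu4NF (3 equiv), AcOH (3 equiv), THF, 0 → 23 °C
Reagents that add atoms: none
Why: Fluoride cleavage of the secondary and the aryl silyl ether, buffered with AcOH so that neither acyl migration to O6 nor retro-aldol opening of the β-hydroxy ketone occurs; the hindered 2,6-disubstituted benzoate is inert.

**Compound list**

1 | (E)-but-2-enal (crotonaldehyde) | C/C=C/C=O | starting material
2 | (3E)-1,1-dibromopenta-1,3-diene | C/C=C/C=C(Br)Br | intermediate
3 | diethyl 2-acetylpropanedioate | CCOC(=O)C(C(C)=O)C(=O)OCC | starting material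
4 | diethyl 2-{1-[(trifluoromethanesulfonyl)oxy]ethylidene}propanedioate | CCOC(=O)C(=C(C)OS(=O)(=O)C(F)(F)F)C(=O)OCC | intermediate
5 | lithium (3E)-pent-3-en-1-yn-1-ide | [Li]C#C/C=C/C | intermediate
6 | chloro[(3E)-pent-3-en-1-yn-1-yl]zinc | Cl[Zn]C#C/C=C/C | intermediate
7 | diethyl 2-[(5E)-hept-5-en-3-yn-2-ylidene]propanedioate | CCOC(=O)C(=C(C)C#C/C=C/C)C(=O)OCC | intermediate
8 | 2-[(5E)-hept-5-en-3-yn-2-ylidene]propane-1,3-diol | OCC(CO)=C(C)C#C/C=C/C | intermediate
9 | (6E)-2-(hydroxymethyl)-3-methylocta-2,6-dien-4-ynal (2E/2Z mixture) | O=CC(CO)=C(C)C#C/C=C/C | intermediate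
10 | 4-methyl-6-[(1E)-prop-1-en-1-yl]-2H-pyran-3-carbaldehyde | O=CC1=C(C)C=C(/C=C/C)OC1 | intermediate
11 | tert-butyl(dimethyl)[({4-methylidene-6-[(1E)-prop-1-en-1-yl]-2H-pyran-3(4H)-ylidene}methyl)oxy]silane (enol ether geometry not defined) | C=C1C=C(/C=C/C)OCC1=CO[Si](C)(C)C(C)(C)C | intermediate
12 | 2-oxopropanal (methylglyoxal) | CC(=O)C=O | starting material
13 | 4-[(2R)-2-{[tert-butyl(dimethyl)silyl]oxy}-3-oxobutyl]-6-[(1E)-prop-1-en-1-yl]-2H-pyran-3-carbaldehyde | CC(=O)[C@H](O[Si](C)(C)C(C)(C)C)CC1=C(C=O)COC(/C=C/C)=C1 | intermediate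
14 | (6R,7S)-6-{[tert-butyl(dimethyl)silyl]oxy}-7-hydroxy-7-methyl-3-[(1E)-prop-1-en-1-yl]-6,7-dihydro-1H-isochromen-8(5H)-one | C/C=C/C1=CC2=C(CO1)C(=O)[C@@](C)(O)[C@H](O[Si](C)(C)C(C)(C)C)C2 | intermediate
15 | 4-hydroxy-2-methoxy-6-methylbenzoic acid | COc1cc(O)cc(C)c1C(=O)O | starting material
16 | tert-butyl(dimethyl)silyl 4-{[tert-butyl(dimethyl)silyl]oxy}-2-methoxy-6-methylbenzoate | COc1cc(O[Si](C)(C)C(C)(C)C)cc(C)c1C(=O)O[Si](C)(C)C(C)(C)C | intermediate
17 | 4-{[tert-butyl(dimethyl)silyl]oxy}-2-methoxy-6-methylbenzoyl chloride | COc1cc(O[Si](C)(C)C(C)(C)C)cc(C)c1C(Cl)=O | intermediate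
18 | (6R,7S)-6-{[tert-butyl(dimethyl)silyl]oxy}-7-methyl-8-oxo-3-[(1E)-prop-1-en-1-yl]-5,6,7,8-tetrahydro-1H-isochromen-7-yl 4-{[tert-butyl(dimethyl)silyl]oxy}-2-methoxy-6-methylbenzoate | C/C=C/C1=CC2=C(CO1)C(=O)[C@@](C)(OC(=O)c1c(C)cc(O[Si](C)(C)C(C)(C)C)cc1OC)[C@H](O[Si](C)(C)C(C)(C)C)C2 | intermediate
19 | (6R,7S)-6-hydroxy-7-methyl-8-oxo-3-[(1E)-prop-1-en-1-yl]-5,6,7,8-tetrahydro-1H-isochromen-7-yl 4-hydroxy-2-methoxy-6-methylbenzoate | C/C=C/C1=CC2=C(CO1)C(=O)[C@@](C)(OC(=O)c1c(C)cc(O)cc1OC)[C@H](O)C2 | target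

**Step count and weak points**

Total steps: 11. Longest linear sequence: 9 (steps 2, 3, 4, 5, 6, 7, 8, 10, 11; the branch through step 1 is equally long).

The three steps most likely to fail are steps 5, 7 and 8.

Step 5 (mono-oxidation and amine-triggered closure of ring A; untested, and 10 and 11 may polymerise). The fallback makes ring A last; it sets out from 9 and comes back to the route only at 19.
- TBSOTf/Et3N silylates both the alcohol and the formyl group of 9 to the bis-silyl dienol ether F1.
- The copper-catalysed aldol with 12 gives the open-chain keto aldehyde F2. Only its 2E isomer, with the formyl group cis to the new side chain, can cyclise; the 2Z isomer is equilibrated with a trace of iodine.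
- The triazolium-catalysed benzoin closes ring B to the alkynyl ketol F3.
- LiN(SiMe3)2 and 17 give the ester F4.
- Bu4NF/AcOH frees the triol F5.
- Ph3PAuNTf2 (2 mol %, CH2Cl2) closes ring A by 6-endo-dig hydroalkoxylation of the polarised ynenone, the oxygen attacking the alkyne carbon that bears the propenyl group, to give 19.

Step 7 (low ee with methylglyoxal, attack through C4 of ring A, or incomplete silyl transfer). The C5–C6 bond is made by a cycloaddition instead of an open-chain aldol; the fallback sets out from 11 and comes back at 13.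
- Ti(Oi-Pr)4/(R)-BINOL (10 mol %, 4 Å sieves, CH2Cl2, −30 °C) with 12 gives the bicyclic silyl acetal F6 by hetero-Diels–Alder reaction. The s-cis diene can bond only through its CH2 terminus, and (R)-BINOL is expected to give the R carbinol as in glyoxylate additions.
- A catalytic amount of TBSOTf at −78 °C opens the acetal with transfer of the silyl group to O6, giving 13.

Step 8 (the carbene may add sluggishly to the electron-rich formyl group, or the catalyst and the C6 centre may be mismatched). Ring B is closed by a reductive, ketyl-based C7–C8 coupling instead; the fallback sets out from 13 and comes back at 14.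
- SmI2 (2.5 equiv, THF, t-BuOH, −78 °C) reduces the conjugated aldehyde to its ketyl, which adds to the ketone to give the 7,8-diol F7. The new C7 hydroxyl is expected trans to the neighbouring silyloxy group, as in pinacol cyclisations of α-alkoxy carbonyl compounds.
- MnO2 in CH2Cl2 oxidises only the allylic secondary C8 hydroxyl and gives 14.

**Further compounds**

F1 | step 5 | tert-butyl{[(6E)-2-({[tert-butyl(dimethyl)silyl]oxy}methyl)-3-methylideneocta-1,6-dien-4-yn-1-yl]oxy}dimethylsilane | C=C(C#C/C=C/C)C(CO[Si](C)(C)C(C)(C)C)=CO[Si](C)(C)C(C)(C)C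
F2 | step 5 | (2E,6E)-3-[(2R)-2-{[tert-butyl(dimethyl)silyl]oxy}-3-oxobutyl]-2-({[tert-butyl(dimethyl)silyl]oxy}methyl)octa-2,6-dien-4-ynal | CC(=O)[C@H](O[Si](C)(C)C(C)(C)C)C/C(C#C/C=C/C)=C(\C=O)CO[Si](C)(C)C(C)(C)C
F3 | step 5 | (5R,6S)-5-{[tert-butyl(dimethyl)silyl]oxy}-2-({[tert-butyl(dimethyl)silyl]oxy}methyl)-6-hydroxy-6-methyl-3-[(3E)-pent-3-en-1-yn-1-yl]cyclohex-2-en-1-one | C/C=C/C#CC1=C(CO[Si](C)(C)C(C)(C)C)C(=O)[C@@](C)(O)[C@H](O[Si](C)(C)C(C)(C)C)C1
F4 | step 5 | (1S,6R)-6-{[tert-butyl(dimethyl)silyl]oxy}-3-({[tert-butyl(dimethyl)silyl]oxy}methyl)-1-methyl-2-oxo-4-[(3E)-pent-3-en-1-yn-1-yl]cyclohex-3-en-1-yl 4-{[tert-butyl(dimethyl)silyl]oxy}-2-methoxy-6-methylbenzoate | C/C=C/C#CC1=C(CO[Si](C)(C)C(C)(C)C)C(=O)[C@@](C)(OC(=O)c2c(C)cc(O[Si](C)(C)C(C)(C)C)cc2OC)[C@H](O[Si](C)(C)C(C)(C)C)C1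
F5 | step 5 | (1S,6R)-6-hydroxy-3-(hydroxymethyl)-1-methyl-2-oxo-4-[(3E)-pent-3-en-1-yn-1-yl]cyclohex-3-en-1-yl 4-hydroxy-2-methoxy-6-methylbenzoate | C/C=C/C#CC1=C(CO)C(=O)[C@@](C)(OC(=O)c2c(C)cc(O)cc2OC)[C@H](O)C1
F6 | step 7 | 1-[(4R)-2-{[tert-butyl(dimethyl)silyl]oxy}-8-[(1E)-prop-1-en-1-yl]-3,9-dioxabicyclo[4.4.0]deca-1(6),7-dien-4-yl]ethan-1-one (acetal carbon as a mixture of epimers) | CC(=O)[C@H]1CC2=C(COC(/C=C/C)=C2)C(O[Si](C)(C)C(C)(C)C)O1
F7 | step 8 | (6R,7R)-6-{[tert-butyl(dimethyl)silyl]oxy}-7-methyl-3-[(1E)-prop-1-en-1-yl]-5,6,7,8-tetrahydro-1H-isochromene-7,8-diol (C8 epimers; same spatial arrangement at C7 as in 14) | C/C=C/C1=CC2=C(CO1)C(O)[C@@](C)(O)[C@H](O[Si](C)(C)C(C)(C)C)C2
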